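**Plan**

- Cuts: the three MOM ethers come off last. The C3 centre is traced back to racemic ketone 21 through a reduction/oxidation pair. Ring C is then cut in one operation at O1–C8a, C4–C4a and O1–C2, giving 3,5-bis(methoxymethoxy)benzyne (from silyl triflate 18) and 2-arylacrylic acid 9.
- Enabling feature: in ring A, C8a (bearing O1) and C4a (bearing the C4 carbonyl) are neighbours, and only C4a has an oxygenated neighbour (C5). An aryne across C4a–C8a is therefore polarised by the C5 ether to take a carboxylate oxygen at C8a and the acyl group at C4a. C2 is the terminal alkene carbon beta to that acyl group, so the new phenoxide closes ring C.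
- Forward order: ring D by propargyl ether Claisen cyclisation on 3',4'-dihydroxyacetophenone, then acetyl to enol triflate to acrylic acid 9 (steps 1–5). Aryne precursor 18 from 5-bromoresorcinol by carbamate-directed ortho-silylation (steps 6–10). Ring C is closed onto ring A in step 11.
- Stereochemistry: C3 is set by dynamic kinetic resolution in a Ru-catalysed asymmetric transfer hydrogenation ((S,S)-TsDPEN) to the cis-(3S,4S) alcohol. Non-basic oxidation returns the (3S) ketone, and base-free acid removes the MOM groups.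

Key step: step 11

Remark: C3 of a 3-arylchroman-4-one epimerises readily with base, so it is set late and every later operation is kept base-free; the C3 centre of the target is S by the CIP rules.

**Route**

Step 1
Reactants: 1 1-(3,4-dihydroxyphenyl)ethanone; 2 3-chloro-3-methylbut-1-yne
Product: 3 1-[3-hydroxy-4-(2-methylbut-3-yn-2-yloxy)phenyl]ethanone
Conditions: K2CO3 (1.0 equiv), KI, CuI (5 mol%), DMF, 60 °C, argon
Reagents that add atoms: none
Why: Copper-assisted propargylic Williamson etherification: with one equivalent of weak base only the more acidic 4-OH (para to the acetyl group) is ionised, so the tertiary propargyl group should go to O4 and leave the 3-OH free.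

Step 2
Reactants: 3 1-[3-hydroxy-4-(2-methylbut-3-yn-2-yloxy)phenyl]ethanone
Product: 5 1-(8-hydroxy-2,2-dimethyl-2H-chromen-6-yl)ethanone, via ortho-allenyl catechol 4 (not isolated)
Conditions: N,N-diethylaniline, 190 °C
Reagents that add atoms: none
Why: Aromatic propargyl Claisen rearrangement, enolisation to the ortho-allenyl phenol, 1,5-hydrogen shift and oxa-6π electrocyclisation should give the 2,2-dimethylchromene; the ether oxygen has only one free ortho carbon (the other carries the OH), which fixes the regiochemistry.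

Step 3
Reactants: 5 1-(8-hydroxy-2,2-dimethyl-2H-chromen-6-yl)ethanone
Product: 6 1-[8-(methoxymethoxy)-2,2-dimethyl-2H-chromen-6-yl]ethanone
Conditions: MOMCl, i-Pr2NEt, CH2Cl2, 0 °C to rt
Reagents that add atoms: chloromethyl methyl ether, COCCl
Why: Standard O-alkylation of a phenol to its MOM ether, chosen because it survives fluoride, strong base and hydride and is removed by mild acid at the end.

Step 4
Reactants: 6 1-[8-(methoxymethoxy)-2,2-dimethyl-2H-chromen-6-yl]ethanone
Product: 7 1-[8-(methoxymethoxy)-2,2-dimethyl-2H-chromen-6-yl]ethenyl trifluoromethanesulfonate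
Conditions: KN(SiMe3)2, THF, −78 °C; then PhNTf2, −78 to 0 °C
Reagents that add atoms: N-phenylbis(trifluoromethanesulfonimide), O=S(=O)(N(c1ccccc1)S(=O)(=O)C(F)(F)F)C(F)(F)F
Why: Kinetic deprotonation of the methyl ketone and O-triflation of the potassium enolate should give the 1-arylvinyl triflate (enol triflate formation), to be used without prolonged storage.

Step 5
Reactants: 7 1-[8-(methoxymethoxy)-2,2-dimethyl-2H-chromen-6-yl]ethenyl trifluoromethanesulfonate
Product: 9 2-[8-(methoxymethoxy)-2,2-dimethyl-2H-chromen-6-yl]prop-2-enoic acid, via mixed acetic anhydride 8 (not isolated)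
Conditions: Pd(OAc)2 (5 mol%), dppp (5 mol%), KOAc (4 equiv), CO (1 atm), DMSO, 60 °C; aqueous work-up at pH 4–5
Reagents that add atoms: carbon monoxide, [C-]#[O+]; potassium acetate, CC(=O)[O-].[K+] (one oxygen, through the mixed anhydride); water, O (hydrolysis of the mixed anhydride on work-up)
Why: Palladium-catalysed hydroxycarbonylation of an enol triflate: oxidative addition, CO insertion and capture of the acyl-palladium species by acetate give the mixed anhydride, which is hydrolysed on work-up to the 2-arylacrylic acid.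

Step 6
Reactants: 10 5-bromobenzene-1,3-diol
Product: 11 1-bromo-3,5-bis(methoxymethoxy)benzene
Conditions: MOMCl (2.5 equiv), i-Pr2NEt, CH2Cl2, 0 °C to rt
Reagents that add atoms: chloromethyl methyl ether, COCCl
Why: Double O-alkylation of a symmetrical resorcinol; the bromine marks the one position that will carry the third oxygen of ring A.

Step 7
Reactants: 11 1-bromo-3,5-bis(methoxymethoxy)benzene
Product: 12 3,5-bis(methoxymethoxy)phenol
Conditions: Pd2(dba)3 (1 mol%), t-BuXPhos (4 mol%), KOH (3 equiv), 1,4-dioxane/H2O, 100 °C; neutralisation with NaH2PO4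
Reagents that add atoms: potassium hydroxide, [K+].[OH-]
Why: Palladium-catalysed hydroxylation of an aryl bromide (Buchwald–Hartwig-type C–O coupling with hydroxide); MOM ethers are stable to hot aqueous base.

Step 8
Reactants: 12 3,5-bis(methoxymethoxy)phenol
Product: 13 3,5-bis(methoxymethoxy)phenyl N-(propan-2-yl)carbamate
Conditions: i-PrNCO, Et3N (cat.), CH2Cl2, rt
Reagents that add atoms: 2-isocyanatopropane, CC(C)N=C=O
Why: Addition of the phenol to the isocyanate installs a carbamate that is both a strong ortho-director and easily removed later.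

Step 9
Reactants: 13 3,5-bis(methoxymethoxy)phenyl N-(propan-2-yl)carbamate
Product: 16 3,5-bis(methoxymethoxy)-2-(trimethylsilyl)phenyl N-(propan-2-yl)carbamate, via N-silyl carbamate 14 (not isolated), via C-silylated N-silyl carbamate 15 (not isolated)
Conditions: TBSOTf, TMEDA, Et2O, 0 °C to rt; n-BuLi, TMEDA, −78 °C; TMSCl, −78 °C to rt; cold aq. NaHSO4
Reagents that add atoms: chlorotrimethylsilane, C[Si](C)(C)Cl
Why: Directed ortho-metalation after in-situ N-silylation: the O-carbamate is a stronger director than OMOM, so lithiation should occur at C2 (between carbamate and OMOM, equivalent to C6) and not between the two OMOM groups, and the N–Si bond is hydrolysed on work-up.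

Step 10
Reactants: 16 3,5-bis(methoxymethoxy)-2-(trimethylsilyl)phenyl N-(propan-2-yl)carbamate
Product: 18 3,5-bis(methoxymethoxy)-2-(trimethylsilyl)phenyl trifluoromethanesulfonate, via ortho-silyl phenol 17 (not isolated)
Conditions: Et2NH, DBU, MeCN, 40 °C; then PhNTf2, rt
Reagents that add atoms: N-phenylbis(trifluoromethanesulfonimide), O=S(=O)(N(c1ccccc1)S(=O)(=O)C(F)(F)F)C(F)(F)F
Why: E1cB cleavage of the N–H carbamate (the isocyanate is trapped by Et2NH as a urea) frees the phenoxide, which is triflated in the same flask to the ortho-silylaryl triflate.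

Step 11
Reactants: 9 2-[8-(methoxymethoxy)-2,2-dimethyl-2H-chromen-6-yl]prop-2-enoic acid; 18 3,5-bis(methoxymethoxy)-2-(trimethylsilyl)phenyl trifluoromethanesulfonate
Product: 21 rac-5,7-bis(methoxymethoxy)-3-[8-(methoxymethoxy)-2,2-dimethyl-2H-chromen-6-yl]-2,3-dihydro-4H-chromen-4-one, via aryne 19 (not isolated), via ortho-hydroxyaryl enone 20 (not isolated)
Conditions: CsF (4 equiv), 18 (1.5 equiv), THF, 125 °C, sealed tube
Reagents that add atoms: none
Why: Fluoride unmasks benzyne 19 from 18 and turns acid 9 into its carboxylate, whose oxygen adds to the aryne carbon remote from the flanking OMOM group (the future C8a), so that the aryl anion sits on the carbon next to that ether oxygen (the future C4a), as the inductive effect of a 3-alkoxy group and the distortion of the triple bond demand. The anion attacks the adjacent ester carbonyl (4-exo-trig) and the four-membered alkoxide opens at the acyl–oxygen bond, a net insertion of the aryne into the C–O bond of the carboxylate that delivers the phenoxide of enone 20 with O1–C8a and C4–C4a made. This phenoxide closes ring C by 6-endo-trig oxa-Michael addition onto the terminal CH2 (C2), and the enolate takes back the acid proton from bifluoride. The closest known reaction type is the insertion of arynes into the C–O bond of carboxylic acids to give ortho-hydroxyaryl ketones, which with α,β-unsaturated acids continues to chroman-4-ones. C3 arises by protonation of a flat enolate and is deliberately racemic here, to be set in steps 12 and 13. The step needs regiocontrol on the unsymmetrical aryne, secured by the C5 OMOM group beside the triple bond, and carbonyl attack of the aryl anion in preference to protonation or conjugate addition, favoured by aprotic THF, the high temperature and the proximity of the carbonyl.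

Step 12
Reactants: 21 rac-5,7-bis(methoxymethoxy)-3-[8-(methoxymethoxy)-2,2-dimethyl-2H-chromen-6-yl]-2,3-dihydro-4H-chromen-4-one
Product: 22 (3S,4S)-5,7-bis(methoxymethoxy)-3-[8-(methoxymethoxy)-2,2-dimethyl-2H-chromen-6-yl]-3,4-dihydro-2H-chromen-4-ol
Conditions: RuCl(p-cymene)[(S,S)-TsDPEN] (3 mol%), HCO2H/Et3N (2:3, amine in excess), EtOAc, 40 °C
Reagents that add atoms: none
Why: Noyori–Ikariya asymmetric transfer hydrogenation under dynamic kinetic resolution: Et3N equilibrates the C3 epimers of 21 through the enol, and the (S,S) catalyst should reduce only the (3S) ketone with hydride arriving opposite the 3-aryl group, so that C4 (S) is set by the catalyst and C3 (S) by its cis relation to the new carbinol.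

Step 13
Reactants: 22 (3S,4S)-5,7-bis(methoxymethoxy)-3-[8-(methoxymethoxy)-2,2-dimethyl-2H-chromen-6-yl]-3,4-dihydro-2H-chromen-4-ol
Product: 23 (3S)-5,7-bis(methoxymethoxy)-3-[8-(methoxymethoxy)-2,2-dimethyl-2H-chromen-6-yl]-2,3-dihydro-4H-chromen-4-one
Conditions: Dess–Martin periodinane, CH2Cl2, 0 °C to rt; Na2S2O3 / pH 7 phosphate work-up
Reagents that add atoms: none
Why: Dess–Martin oxidation of the benzylic alcohol under non-basic conditions removes the auxiliary C4 centre and should leave C3 untouched (its descriptor stays S because the priority order at C3 does not change).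

Step 14
Reactants: 23 (3S)-5,7-bis(methoxymethoxy)-3-[8-(methoxymethoxy)-2,2-dimethyl-2H-chromen-6-yl]-2,3-dihydro-4H-chromen-4-one
Product: 24 (3S)-5,7-dihydroxy-3-(8-hydroxy-2,2-dimethyl-2H-chromen-6-yl)-2,3-dihydro-4H-chromen-4-one
Conditions: HCl (1.25 M in MeOH), 0 °C to rt
Reagents that add atoms: none
Why: Acid-catalysed acetal exchange with methanol should cleave the three aryl MOM ethers (the 5-O-MOM beside the carbonyl first) as dimethoxymethane; no base is present to remove the C3–H, and cold dilute acid should leave the chromene alkene alone.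

**Compound list**

1 | 1-(3,4-dihydroxyphenyl)ethanone | CC(=O)c1ccc(O)c(O)c1 | starting material
2 | 3-chloro-3-methylbut-1-yne | CC(C)(Cl)C#C | starting material
3 | 1-[3-hydroxy-4-(2-methylbut-3-yn-2-yloxy)phenyl]ethanone | CC(=O)c1ccc(OC(C)(C)C#C)c(O)c1 | intermediate
4 | 1-[3,4-dihydroxy-5-(3-methylbuta-1,2-dien-1-yl)phenyl]ethanone (ortho-allenyl catechol, not isolated) | CC(=O)c1cc(O)c(O)c(C=C=C(C)C)c1 | intermediate
5 | 1-(8-hydroxy-2,2-dimethyl-2H-chromen-6-yl)ethanone | CC(=O)c1cc(O)c2OC(C)(C)C=Cc2c1 | intermediate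
6 | 1-[8-(methoxymethoxy)-2,2-dimethyl-2H-chromen-6-yl]ethanone | CC(=O)c1cc(OCOC)c2OC(C)(C)C=Cc2c1 | intermediate
7 | 1-[8-(methoxymethoxy)-2,2-dimethyl-2H-chromen-6-yl]ethenyl trifluoromethanesulfonate | C=C(OS(=O)(=O)C(F)(F)F)c1cc(OCOC)c2OC(C)(C)C=Cc2c1 | intermediate
8 | acetic 2-[8-(methoxymethoxy)-2,2-dimethyl-2H-chromen-6-yl]prop-2-enoic anhydride (mixed anhydride, not isolated) | C=C(C(=O)OC(C)=O)c1cc(OCOC)c2OC(C)(C)C=Cc2c1 | intermediate
9 | 2-[8-(methoxymethoxy)-2,2-dimethyl-2H-chromen-6-yl]prop-2-enoic acid | C=C(C(=O)O)c1cc(OCOC)c2OC(C)(C)C=Cc2c1 | intermediate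
10 | 5-bromobenzene-1,3-diol | Oc1cc(O)cc(Br)c1 | starting material
11 | 1-bromo-3,5-bis(methoxymethoxy)benzene | COCOc1cc(Br)cc(OCOC)c1 | intermediate
12 | 3,5-bis(methoxymethoxy)phenol | COCOc1cc(O)cc(OCOC)c1 | intermediate
13 | 3,5-bis(methoxymethoxy)phenyl N-(propan-2-yl)carbamate | CC(C)NC(=O)Oc1cc(OCOC)cc(OCOC)c1 | intermediate
14 | 3,5-bis(methoxymethoxy)phenyl N-(tert-butyldimethylsilyl)-N-(propan-2-yl)carbamate (not isolated) | CC(C)N(C(=O)Oc1cc(OCOC)cc(OCOC)c1)[Si](C)(C)C(C)(C)C | intermediate
15 | 3,5-bis(methoxymethoxy)-2-(trimethylsilyl)phenyl N-(tert-butyldimethylsilyl)-N-(propan-2-yl)carbamate (not isolated) | CC(C)N(C(=O)Oc1cc(OCOC)cc(OCOC)c1[Si](C)(C)C)[Si](C)(C)C(C)(C)C | intermediate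
16 | 3,5-bis(methoxymethoxy)-2-(trimethylsilyl)phenyl N-(propan-2-yl)carbamate | CC(C)NC(=O)Oc1cc(OCOC)cc(OCOC)c1[Si](C)(C)C | intermediate
17 | 3,5-bis(methoxymethoxy)-2-(trimethylsilyl)phenol (not isolated) | COCOc1cc(O)c([Si](C)(C)C)c(OCOC)c1 | intermediate
18 | 3,5-bis(methoxymethoxy)-2-(trimethylsilyl)phenyl trifluoromethanesulfonate | COCOc1cc(OS(=O)(=O)C(F)(F)F)c([Si](C)(C)C)c(OCOC)c1 | intermediate
19 | 3,5-bis(methoxymethoxy)benzyne (1,2-didehydro-3,5-bis(methoxymethoxy)benzene, not isolated) | COCOC1=CC(OCOC)=CC#C1 | intermediate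
20 | 1-[2-hydroxy-4,6-bis(methoxymethoxy)phenyl]-2-[8-(methoxymethoxy)-2,2-dimethyl-2H-chromen-6-yl]prop-2-en-1-one (formed as its phenoxide, not isolated) | C=C(C(=O)c1c(O)cc(OCOC)cc1OCOC)c1cc(OCOC)c2OC(C)(C)C=Cc2c1 | intermediate
21 | rac-5,7-bis(methoxymethoxy)-3-[8-(methoxymethoxy)-2,2-dimethyl-2H-chromen-6-yl]-2,3-dihydro-4H-chromen-4-one | COCOc1cc(OCOC)c2C(=O)C(COc2c1)c1cc(OCOC)c2OC(C)(C)C=Cc2c1 | intermediate
22 | (3S,4S)-5,7-bis(methoxymethoxy)-3-[8-(methoxymethoxy)-2,2-dimethyl-2H-chromen-6-yl]-3,4-dihydro-2H-chromen-4-ol (3,4-cis) | CC1(C)C=Cc2cc([C@H]3COc4cc(OCOC)cc(OCOC)c4[C@H]3O)cc(OCOC)c2O1 | intermediate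
23 | (3S)-5,7-bis(methoxymethoxy)-3-[8-(methoxymethoxy)-2,2-dimethyl-2H-chromen-6-yl]-2,3-dihydro-4H-chromen-4-one | CC1(C)C=Cc2cc([C@H]3COc4cc(OCOC)cc(OCOC)c4C3=O)cc(OCOC)c2O1 | intermediate
24 | (3S)-5,7-dihydroxy-3-(8-hydroxy-2,2-dimethyl-2H-chromen-6-yl)-2,3-dihydro-4H-chromen-4-one | CC1(C)C=Cc2cc([C@H]3COc4cc(O)cc(O)c4C3=O)cc(O)c2O1 | target

**Step count and risks**

Total step count: 14. Longest linear sequence: 9 steps (10 to 24 through steps 6–14; the branch from 1 through steps 1–5 and 11–14 is equally long).

Steps most likely to fail: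

1. Step 11. The aryl anion may be protonated before the acyl shift (plain O-arylation), may add in conjugate fashion to the acrylate, or the aryne may be consumed by the product enolate or the chromene alkene. The fallback sets out from 13 and 9 and returns at 21, replacing the aryne by a low-temperature anionic Fries shift. Carbamate 13 is N-silylated and lithiated as in step 9 but quenched with I2, giving 2-iodo-3,5-bis(methoxymethoxy)phenyl N-(tert-butyldimethylsilyl)-N-(propan-2-yl)carbamate F1, hydrolysed on work-up to 2-iodo-3,5-bis(methoxymethoxy)phenyl N-(propan-2-yl)carbamate F2. Et2NH/DBU in MeCN then frees 2-iodo-3,5-bis(methoxymethoxy)phenol F3. Steglich esterification with acid 9 (EDC·HCl, DMAP, CH2Cl2) gives 2-iodo-3,5-bis(methoxymethoxy)phenyl 2-[8-(methoxymethoxy)-2,2-dimethyl-2H-chromen-6-yl]prop-2-enoate F4. Iodine–lithium exchange (n-BuLi, THF, −100 °C) generates the same ortho-metalated aryl ester at a defined position; its 1,3-O-to-C acyl shift gives the phenoxide of 20, which should cyclise on warming to 21.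

2. Step 12. Hydride transfer to the hindered, electron-rich C4 carbonyl beside the C5 ether may be slow, racemisation and reduction may couple poorly (low diastereo- or enantioselectivity), or the benzylic alcohol may ionise. The fallback sets out from 21 and returns at 23, setting C3 by enantioselective protonation instead of reduction. Ketone 21 is converted (LiN(SiMe3)2, THF, −78 °C; TMSCl) into [5,7-bis(methoxymethoxy)-3-[8-(methoxymethoxy)-2,2-dimethyl-2H-chromen-6-yl]-2H-chromen-4-yl]oxy-trimethylsilane F5. This silyl enol ether is protonated with phenol under catalysis by a BINOL-derived chiral N-triflyl thiophosphoramide (toluene, rt), the catalyst antipode being chosen to give the (3S) ketone 23.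

3. Step 14. The C3 configuration may erode by acid-catalysed enolisation during MOM cleavage, or methanol/HCl may add across the chromene double bond. The fallback sets out from 21 and returns at 24, deprotecting before any stereochemistry is at stake. Racemic 21 is treated with HCl/MeOH (50 °C) to give rac-5,7-dihydroxy-3-(8-hydroxy-2,2-dimethyl-2H-chromen-6-yl)-2,3-dihydro-4H-chromen-4-one F6, which is resolved by preparative chromatography on an amylose tris(3,5-dimethylphenylcarbamate) phase with a neutral eluent to give 24. The (3R)-5,7-dihydroxy-3-(8-hydroxy-2,2-dimethyl-2H-chromen-6-yl)-2,3-dihydro-4H-chromen-4-one F7 is racemised with a trace of Et3N and recycled.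

**Further compounds**

F1 | step 11 | 2-iodo-3,5-bis(methoxymethoxy)phenyl N-(tert-butyldimethylsilyl)-N-(propan-2-yl)carbamate | CC(C)N(C(=O)Oc1cc(OCOC)cc(OCOC)c1I)[Si](C)(C)C(C)(C)C
F2 | step 11 | 2-iodo-3,5-bis(methoxymethoxy)phenyl N-(propan-2-yl)carbamate | CC(C)NC(=O)Oc1cc(OCOC)cc(OCOC)c1I
F3 | step 11 | 2-iodo-3,5-bis(methoxymethoxy)phenol | COCOc1cc(O)c(I)c(OCOC)c1
F4 | step 11 | 2-iodo-3,5-bis(methoxymethoxy)phenyl 2-[8-(methoxymethoxy)-2,2-dimethyl-2H-chromen-6-yl]prop-2-enoate | C=C(C(=O)Oc1cc(OCOC)cc(OCOC)c1I)c1cc(OCOC)c2OC(C)(C)C=Cc2c1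
F5 | step 12 | [5,7-bis(methoxymethoxy)-3-[8-(methoxymethoxy)-2,2-dimethyl-2H-chromen-6-yl]-2H-chromen-4-yl]oxy-trimethylsilane | COCOc1cc(OCOC)c2C(O[Si](C)(C)C)=C(COc2c1)c1cc(OCOC)c2OC(C)(C)C=Cc2c1
F6 | step 14 | rac-5,7-dihydroxy-3-(8-hydroxy-2,2-dimethyl-2H-chromen-6-yl)-2,3-dihydro-4H-chromen-4-one | CC1(C)C=Cc2cc(C3COc4cc(O)cc(O)c4C3=O)cc(O)c2O1
F7 | step 14 | (3R)-5,7-dihydroxy-3-(8-hydroxy-2,2-dimethyl-2H-chromen-6-yl)-2,3-dihydro-4H-chromen-4-one | CC1(C)C=Cc2cc([C@@H]3COc4cc(O)cc(O)c4C3=O)cc(O)c2O1
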